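Numbering: ring A = C1–C5 and C10, ring B = C5–C10, ring C = C8, C17, C15, C14=C13, C12, C11, C9. The enabling feature is the C7(OAc)–C8(OH)–C17(=O) array across rings B and C, an α,β-dioxygenated ketone that is the aldol adduct of the ring-C C8=C17 enediol and a C7 carbonyl carbon.
Cuts, in retro order: acyl groups and C11 ketone (from a C11 silyl ether); C7–C8 (Mukaiyama-type aldol, ring B); C8–C17 (acyloin, ring C); C9–C11 (auxiliary aldol with a Z aldehyde ester from 4-methylanisole); C1/C2 oxygens; C10–C9 and C5–C6 (conjugate addition and enolate alkylation on 2,4,4-trimethylcyclohexenone).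
Forward: ring A is bought; both side chains are set on it in one step; the all-cis triol is built; the C11–C17 chain is joined by aldol; ring C closes by acyloin condensation with chlorosilane; ring B closes in the key step; acyl groups go on and C11 is oxidised last.
Stereochemistry: C5 from a chiral copper catalyst and C10 trans to it; C3 from α-face epoxidation and Wharton transposition; C1 and C2 from hydroxyl-directed osmylation; C9 from an oxazolidinone auxiliary; C7 and C8 from the chair closure of ring B.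
Two design points: C7 enters the key step as its diallyl acetal (oxocarbenium ion under silyl triflate), because an aldehyde cannot be unveiled next to the enediol ether; C11 stays a silyl ether until the end, so C9 never lies between two carbonyl groups before the final step.

Key step: step 18

Assumption: the enantiomer of the copper/NHC catalyst in step 1 is taken to be the one that gives the (1S,2R) keto ester; atom numbers are those of the target, and α/β mean the face opposite to / on the side of the C10 methyl group.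

Step 1
Reactants: 1 2,4,4-trimethylcyclohex-2-en-1-one; 2 vinylmagnesium bromide; 3 tert-butyl bromoacetate
Product: 5 tert-butyl 2-[(1S,2R)-2-ethenyl-1,3,3-trimethyl-6-oxocyclohexyl]acetate, via bromomagnesium enolate 4 (not isolated)
Conditions: Cu(OTf)2 (3 mol %), chiral imidazolinium NHC precursor (4 mol %), 2, Et2O, −30 °C; then 3, DMPU, −30 → 0 °C
Reagents that add atoms: vinylmagnesium bromide (2) C=C[Mg]Br; tert-butyl bromoacetate (3) CC(C)(C)OC(=O)CBr
Why: Copper-catalysed asymmetric conjugate addition followed by alkylation of the regiodefined magnesium enolate (tandem 1,4-addition/enolate trapping) should set C5 under catalyst control and C10 by entry of the bromoacetate trans to the neighbouring C5 vinyl group.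

Step 2
Reactants: 5 tert-butyl 2-[(1S,2R)-2-ethenyl-1,3,3-trimethyl-6-oxocyclohexyl]acetate
Product: 6 tert-butyl 2-[(1S,6R)-6-ethenyl-1,5,5-trimethyl-2-oxocyclohex-3-en-1-yl]acetate
Conditions: IBX, DMSO/PhF, 70 °C
Reagents that add atoms: none
Why: IBX-mediated dehydrogenation of the ketone can only introduce the C2=C3 double bond because C10 is quaternary, and neither the ester nor the vinyl group is touched.

Step 3
Reactants: 6 tert-butyl 2-[(1S,6R)-6-ethenyl-1,5,5-trimethyl-2-oxocyclohex-3-en-1-yl]acetate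
Product: 7 2α,3α-epoxy ketone of 6
Conditions: 30% H2O2, NaOH (cat.), MeOH, 0 °C
Reagents that add atoms: hydrogen peroxide OO
Why: Weitz–Scheffer nucleophilic epoxidation, in which hydroperoxide should add axially to C3 from the α face, away from the pseudoaxial β-methyl groups on C4 and C10, so that the cis-epoxide sets C2 and C3 on the α face.

Step 4
Reactants: 7 2α,3α-epoxy ketone of 6
Product: 9 tert-butyl ester allylic alcohol with C1=C2 and 3α-OH, via C1 hydrazone 8 (not isolated)
Conditions: N2H4·H2O, AcOH (cat.), MeOH, 0 °C → rt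
Reagents that add atoms: none
Why: Wharton transposition, in which the C1 hydrazone fragments with loss of dinitrogen to the C1=C2 alkene while the C3–O bond is not broken, so C3 keeps its α oxygen, and the tert-butyl ester resists hydrazine.

Step 5
Reactants: 9 tert-butyl ester allylic alcohol with C1=C2 and 3α-OH
Product: 11 1α,2α,3α-triol tert-butyl ester, via TMEDA-ligated osmate ester 10 (not isolated)
Conditions: OsO4 (1.05 equiv), TMEDA, CH2Cl2, −78 °C; then aq. Na2SO3, THF, reflux
Reagents that add atoms: osmium tetroxide O=[Os](=O)(=O)=O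
Why: Hydrogen-bond-directed dihydroxylation, in which the OsO4·TMEDA complex is held by the C3 hydroxyl and should add to the α face of C1=C2 (also the face away from the β-methyl groups), setting C1 and C2 syn to C3, while the vinyl group on the doubly neopentyl C5 is not reached at −78 °C by one equivalent.

Step 6
Reactants: 11 1α,2α,3α-triol tert-butyl ester
Product: 13 2-O-triethylsilyl 1,3-O-di-tert-butylsilylene tert-butyl ester, via C2 triethylsilyl ether 12 (not isolated)
Conditions: TESOTf (1.05 equiv), 2,6-lutidine, CH2Cl2, −78 °C; then t-Bu2Si(OTf)2, −78 → 0 °C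
Reagents that add atoms: triethylsilyl triflate CC[Si](CC)(CC)OS(=O)(=O)C(F)(F)F; di-tert-butylsilyl bis(triflate) CC(C)(C)[Si](OS(=O)(=O)C(F)(F)F)(OS(=O)(=O)C(F)(F)F)C(C)(C)C
Why: Silyl ether formation in order of accessibility, the equatorial C2 hydroxyl taking the triethylsilyl group first, after which only the two axial, 1,3-related hydroxyls at C1 and C3 remain to be bridged as a six-membered silylene.

Step 7
Reactants: 13 2-O-triethylsilyl 1,3-O-di-tert-butylsilylene tert-butyl ester
Product: 15 ring-A carboxylic acid (C8 acid), via trimethylsilyl ester 14 (not isolated)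
Conditions: TMSOTf, 2,6-lutidine, CH2Cl2, 0 °C; then pH 5 buffer
Reagents that add atoms: none
Why: Silyl triflate converts the tert-butyl ester into the silyl ester with loss of 2-methylpropene under lutidine buffering, conditions that leave the silyl ethers and the silylene in place, and the silyl ester hydrolyses on work-up.

Step 8
Reactants: 15 ring-A carboxylic acid (C8 acid); 16 (R)-4-benzyl-1,3-oxazolidin-2-one
Product: 18 ring-A N-acyl oxazolidinone, via mixed pivalic anhydride 17 (not isolated)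
Conditions: PivCl, Et3N, THF, −20 °C; then 16, LiCl, −20 °C → rt
Reagents that add atoms: (R)-4-benzyl-1,3-oxazolidin-2-one (16) O=C1N[C@H](Cc2ccccc2)CO1
Why: N-Acylation of the Evans oxazolidinone through the mixed pivalic anhydride, which is attacked at the less hindered CH2–C(=O) carbonyl, with no stereocenter touched.

Step 9
Reactants: 19 4-methylanisole
Product: 20 1-methoxy-4-methylcyclohexa-1,4-diene
Conditions: Li, NH3 (l), t-BuOH, THF, −78 → −33 °C
Reagents that add atoms: none
Why: Birch reduction of an anisole gives the 2,5-dihydro product in which the methoxy-bearing and the methyl-bearing carbons stay sp2, so the later Z-alkene is locked in a six-membered ring.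

Step 10
Reactants: 20 1-methoxy-4-methylcyclohexa-1,4-diene
Product: 22 methyl (3Z)-4-methyl-6-oxohex-3-enoate, via methoxy hydroperoxide 21 (not isolated)
Conditions: O3 (1 equiv), CH2Cl2/MeOH, NaHCO3, −78 °C; then Me2S, −78 °C → rt
Reagents that add atoms: ozone [O-][O+]=O
Why: Ozonolysis with reductive work-up cleaves the electron-rich enol ether double bond far faster than the trisubstituted alkene, giving the methyl ester from the methoxy carbon and the aldehyde from its neighbour with the ring-derived Z geometry intact.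

Step 11
Reactants: 18 ring-A N-acyl oxazolidinone; 22 methyl (3Z)-4-methyl-6-oxohex-3-enoate
Product: 25 (9R,11S)-syn-aldol imide, via boron enolate 23 (not isolated), via boron aldolate 24 (not isolated)
Conditions: Bu2BOTf, i-Pr2NEt, CH2Cl2, 0 °C; 22, −78 → 0 °C; then pH 7 buffer, MeOH, 30% H2O2, 0 °C
Reagents that add atoms: none
Why: Evans syn-aldol reaction, in which the (Z)-boron enolate reacts through a Zimmerman–Traxler chair on the face away from the benzyl group of the (R)-auxiliary, which should set C9 as R (H α in the target) and the temporary C11 carbinol as S irrespective of the quaternary C10, and the amine base is too weak to move the β,γ-double bond.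

Step 12
Reactants: 25 (9R,11S)-syn-aldol imide
Product: 26 (9R,11S)-11-hydroxy C8/C17 dimethyl diester
Conditions: MeMgBr (2 equiv), MeOH, CH2Cl2, 0 °C
Reagents that add atoms: methanol CO
Why: Magnesium-chelate-assisted transesterification of the β-hydroxy imide with bromomagnesium methoxide releases the auxiliary as the methyl ester forms, without epimerising C9 or moving the skipped alkene.

Step 13
Reactants: 26 (9R,11S)-11-hydroxy C8/C17 dimethyl diester
Product: 27 11-O-tert-butyldimethylsilyl dimethyl diester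
Conditions: TBSOTf, 2,6-lutidine, CH2Cl2, −78 → 0 °C
Reagents that add atoms: tert-butyldimethylsilyl triflate CC(C)(C)[Si](C)(C)OS(=O)(=O)C(F)(F)F
Why: Silylation of the hindered secondary C11 alcohol with a silyl triflate and lutidine gives an ether that must survive sodium, Lewis acid and the first fluoride treatment.

Step 14
Reactants: 27 11-O-tert-butyldimethylsilyl dimethyl diester
Product: 29 C7 primary alcohol, via B-alkyl-9-BBN 28 (not isolated)
Conditions: 9-BBN, THF, 0 °C → rt; then 30% H2O2, aq. NaOAc, 0 °C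
Reagents that add atoms: hydrogen peroxide OO
Why: Brown hydroboration–oxidation, in which 9-BBN adds to the terminal carbon of the monosubstituted vinyl group only, leaving the trisubstituted alkene and both esters, and buffered peroxide gives the primary C7 alcohol.

Step 15
Reactants: 29 C7 primary alcohol
Product: 30 C7 aldehyde
Conditions: Dess–Martin periodinane, NaHCO3, CH2Cl2, 0 °C → rt
Reagents that add atoms: none
Why: Dess–Martin oxidation of the primary alcohol to the aldehyde under buffered, non-basic conditions.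

Step 16
Reactants: 30 C7 aldehyde
Product: 31 C7 diallyl acetal dimethyl diester
Conditions: allyloxytrimethylsilane (3 equiv), TMSOTf (5 mol %), CH2Cl2, −78 °C
Reagents that add atoms: allyloxytrimethylsilane C=CCO[Si](C)(C)C
Why: Silyl-triflate-catalysed acetalisation of the aldehyde with an alkoxysilane at −78 °C gives the diallyl acetal, which is inert to sodium and is the latent C7 oxocarbenium ion.

Step 17
Reactants: 31 C7 diallyl acetal dimethyl diester
Product: 32 ring A linked to the cycloocta-1,4-diene 8,17-bis(trimethylsilyl) enediol ether with C7 diallyl acetal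
Conditions: Na dispersion (4.5 equiv), TMSCl (6 equiv), toluene, 90–110 °C, syringe-pump addition (0.005 M); filtration under argon, used crude
Reagents that add atoms: chlorotrimethylsilane C[Si](C)(C)Cl
Why: Acyloin condensation in the Rühlmann variant, in which electron transfer from sodium couples the two ester carbonyls and chlorotrimethylsilane traps the enediolate and the methoxide, so that neither Dieckmann condensation nor base-induced migration of the skipped alkene can compete, the cis double bond and high dilution favouring the eight-membered ring; no stereocenter is formed.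

Step 18
Reactants: 32 ring A linked to the cycloocta-1,4-diene 8,17-bis(trimethylsilyl) enediol ether with C7 diallyl acetal
Product: 33 6-6-8 tricycle with 7α-allyloxy 8β-trimethylsilyloxy and C17 ketone
Conditions: TMSOTf (0.2 equiv), 2,6-di-tert-butyl-4-methylpyridine (0.3 equiv), CH2Cl2 (0.002 M), −78 → −40 °C
Reagents that add atoms: none
Why: TMSOTf ionises the diallyl acetal to the C7 O-allyl oxocarbenium ion (allyloxytrimethylsilane leaves), C8 of the ring-C 1,2-bis(trimethylsilyloxy)alkene adds to it, and loss of the C17 silyl group to triflate returns the catalyst and leaves the C17 ketone and the C8 silyl ether. The closest known reaction is the Lewis-acid (Mukaiyama-type) addition of acyloin-derived 1,2-bis(silyloxy)alkenes and of simple enol silanes to acetals, used here within one molecule. Ring B closes in a 6-(enolexo)-exo-trig mode through a chair in which the C10 methyl and C9–H are axial and the C9–C11 bond is equatorial. C8 is set by that chair, the C8–C17 bond taking the equatorial site so that ring C is diequatorial on ring B and only the small silyloxy group is syn-axial to the C10 methyl; C7 is set by the oxocarbenium oxygen taking the axial site anti to the C8–O bond, where the dipoles oppose and the allyl group avoids the C8 substituents. The step needs C8 rather than C17 to attack and the acetal rather than a silyl ether to ionise: only attack through C8 gives a six-membered ring (C17 would give a seven-membered one), and the acyclic acetal is the only group that TMSOTf opens at −78 °C, the hindered base keeping triflic acid from stripping the enol silyl groups.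

Step 19
Reactants: 33 6-6-8 tricycle with 7α-allyloxy 8β-trimethylsilyloxy and C17 ketone
Product: 35 tricyclic 2,7,8-triol, via C7 alcohol 34 (not isolated)
Conditions: [CpRu(MeCN)3]PF6 (5 mol %), quinaldic acid (5 mol %), MeOH, 30 °C; then PPTS, rt
Reagents that add atoms: none
Why: Ruthenium π-allyl-catalysed deallylation in methanol frees the C7 hydroxyl as allyl methyl ether leaves, and mild acid methanolysis then removes the triethylsilyl and trimethylsilyl ethers while the tert-butyldimethylsilyl ether and the silylene stay.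

Step 20
Reactants: 35 tricyclic 2,7,8-triol
Product: 36 tricyclic 2,7-diacetate
Conditions: Ac2O, DMAP (cat.), pyridine, CH2Cl2, 0 °C → rt
Reagents that add atoms: acetic anhydride CC(=O)OC(C)=O
Why: DMAP-catalysed acetylation esterifies the two secondary hydroxyls at C2 and C7, whereas the tertiary C8 hydroxyl next to the ketone is too hindered to react under these conditions.

Step 21
Reactants: 36 tricyclic 2,7-diacetate
Product: 37 tricyclic 1,3-diol
Conditions: HF·pyridine, pyridine, THF, 0 °C
Reagents that add atoms: none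
Why: Buffered HF·pyridine cleaves the strained cyclic silylene much faster than the hindered secondary tert-butyldimethylsilyl ether at C11, and the esters are stable to it.

Step 22
Reactants: 37 tricyclic 1,3-diol
Product: 38 tricyclic 1,3-dibenzoate
Conditions: BzCl, DMAP, pyridine, 40 °C
Reagents that add atoms: benzoyl chloride O=C(Cl)c1ccccc1
Why: DMAP-catalysed benzoylation of the two axial hydroxyls at C1 and C3, in which the equatorial C2 acetate is already in the thermodynamically preferred acyl position and should not migrate, and the tertiary C8 hydroxyl stays free.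

Step 23
Reactants: 38 tricyclic 1,3-dibenzoate
Product: 39 C11 alcohol
Conditions: HF·pyridine, THF, rt
Reagents that add atoms: none
Why: Acidic fluoride removes the remaining silyl ether without base, so that no acyl group migrates.

Step 24
Reactants: 39 C11 alcohol
Product: 40 CNP0214674.2
Conditions: Dess–Martin periodinane, NaHCO3, CH2Cl2, 0 °C → rt
Reagents that add atoms: none
Why: Dess–Martin oxidation of the secondary C11 alcohol under neutral buffered conditions gives the C11 ketone last, so that C9, now α to a ketone and β to the C8 hydroxyl, never meets base or acid.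

Compound list
1 | 2,4,4-trimethylcyclohex-2-en-1-one | CC1=CC(C)(C)CCC1=O | starting material
2 | vinylmagnesium bromide | C=C[Mg]Br | starting material
3 | tert-butyl bromoacetate | CC(C)(C)OC(=O)CBr | starting material
4 | bromomagnesium 3-ethenyl-2,4,4-trimethylcyclohex-1-en-1-olate (C5 vinyl β) | Br[Mg]OC1=C(C)[C@H](C=C)C(C)(C)CC1 | intermediate
5 | tert-butyl 2-[(1S,2R)-2-ethenyl-1,3,3-trimethyl-6-oxocyclohexyl]acetate (C1 ketone; C10 methyl β, CH2CO2tBu α; C5 vinyl β) | O=C1[C@@](C)(CC(=O)OC(C)(C)C)[C@H](C=C)C(C)(C)CC1 | intermediate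
6 | tert-butyl 2-[(1S,6R)-6-ethenyl-1,5,5-trimethyl-2-oxocyclohex-3-en-1-yl]acetate (C2=C3 enone) | O=C1[C@@](C)(CC(=O)OC(C)(C)C)[C@H](C=C)C(C)(C)C=C1 | intermediate
7 | 2α,3α-epoxy ketone of 6 | O=C1[C@@](C)(CC(=O)OC(C)(C)C)[C@H](C=C)C(C)(C)[C@H]2O[C@@H]12 | intermediate
8 | C1 hydrazone of 7 | NN=C1[C@@](C)(CC(=O)OC(C)(C)C)[C@H](C=C)C(C)(C)[C@H]2O[C@@H]12 | intermediate
9 | tert-butyl ester allylic alcohol, C1=C2, 3α-OH | O[C@H]1C=C[C@@](C)(CC(=O)OC(C)(C)C)[C@H](C=C)C1(C)C | intermediate
10 | cyclic C1,C2 osmate(VI) ester of 9, TMEDA complex | O=[Os]1(=O)O[C@H]2[C@@H](O1)[C@@](C)(CC(=O)OC(C)(C)C)[C@H](C=C)C(C)(C)[C@H]2O.CN(C)CCN(C)C | intermediate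
11 | 1α,2α,3α-triol tert-butyl ester | O[C@H]1[C@@H](O)[C@@](C)(CC(=O)OC(C)(C)C)[C@H](C=C)C(C)(C)[C@H]1O | intermediate
12 | 2-O-triethylsilyl ether of 11 | CC[Si](CC)(CC)O[C@H]1[C@@H](O)[C@@](C)(CC(=O)OC(C)(C)C)[C@H](C=C)C(C)(C)[C@H]1O | intermediate
13 | 2-O-triethylsilyl 1,3-O-di-tert-butylsilylene tert-butyl ester | CC[Si](CC)(CC)O[C@H]1[C@@H](O[Si]2(C(C)(C)C)C(C)(C)C)[C@@](C)(CC(=O)OC(C)(C)C)[C@H](C=C)C(C)(C)[C@H]1O2 | intermediate
14 | trimethylsilyl ester corresponding to 13 | CC[Si](CC)(CC)O[C@H]1[C@@H](O[Si]2(C(C)(C)C)C(C)(C)C)[C@@](C)(CC(=O)O[Si](C)(C)C)[C@H](C=C)C(C)(C)[C@H]1O2 | intermediate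
15 | ring-A carboxylic acid (C8 acid) | CC[Si](CC)(CC)O[C@H]1[C@@H](O[Si]2(C(C)(C)C)C(C)(C)C)[C@@](C)(CC(=O)O)[C@H](C=C)C(C)(C)[C@H]1O2 | intermediate
16 | (R)-4-benzyl-1,3-oxazolidin-2-one | O=C1N[C@H](Cc2ccccc2)CO1 | starting material
17 | mixed anhydride of 15 with pivalic acid | CC[Si](CC)(CC)O[C@H]1[C@@H](O[Si]2(C(C)(C)C)C(C)(C)C)[C@@](C)(CC(=O)OC(=O)C(C)(C)C)[C@H](C=C)C(C)(C)[C@H]1O2 | intermediate
18 | ring-A N-acyl (R)-4-benzyloxazolidinone | CC[Si](CC)(CC)O[C@H]1[C@@H](O[Si]2(C(C)(C)C)C(C)(C)C)[C@@](C)(CC(=O)N3[C@H](Cc4ccccc4)COC3=O)[C@H](C=C)C(C)(C)[C@H]1O2 | intermediate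
19 | 4-methylanisole | COc1ccc(C)cc1 | starting material
20 | 1-methoxy-4-methylcyclohexa-1,4-diene | COC1=CCC(C)=CC1 | intermediate
21 | methyl (3Z)-6-hydroperoxy-6-methoxy-4-methylhex-3-enoate | COC(=O)C/C=C(/C)CC(OC)OO | intermediate
22 | methyl (3Z)-4-methyl-6-oxohex-3-enoate (C17 ester, Z C14=C13, C11 aldehyde) | COC(=O)C/C=C(/C)CC=O | intermediate
23 | (Z)-dibutylboron enolate of 18 | CC[Si](CC)(CC)O[C@H]1[C@@H](O[Si]2(C(C)(C)C)C(C)(C)C)[C@@](C)(/C=C(\OB(CCCC)CCCC)N3[C@H](Cc4ccccc4)COC3=O)[C@H](C=C)C(C)(C)[C@H]1O2 | intermediate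
24 | dibutylboron aldolate of 25 | CC[Si](CC)(CC)O[C@H]1[C@@H](O[Si]2(C(C)(C)C)C(C)(C)C)[C@@](C)([C@H]([C@@H](OB(CCCC)CCCC)C/C(C)=C\CC(=O)OC)C(=O)N3[C@H](Cc4ccccc4)COC3=O)[C@H](C=C)C(C)(C)[C@H]1O2 | intermediate
25 | (9R,11S)-syn-aldol imide | CC[Si](CC)(CC)O[C@H]1[C@@H](O[Si]2(C(C)(C)C)C(C)(C)C)[C@@](C)([C@H]([C@@H](O)C/C(C)=C\CC(=O)OC)C(=O)N3[C@H](Cc4ccccc4)COC3=O)[C@H](C=C)C(C)(C)[C@H]1O2 | intermediate
26 | (9R,11S)-11-hydroxy C8/C17 dimethyl diester | CC[Si](CC)(CC)O[C@H]1[C@@H](O[Si]2(C(C)(C)C)C(C)(C)C)[C@@](C)([C@H]([C@@H](O)C/C(C)=C\CC(=O)OC)C(=O)OC)[C@H](C=C)C(C)(C)[C@H]1O2 | intermediate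
27 | 11-O-tert-butyldimethylsilyl dimethyl diester | CC[Si](CC)(CC)O[C@H]1[C@@H](O[Si]2(C(C)(C)C)C(C)(C)C)[C@@](C)([C@H]([C@@H](O[Si](C)(C)C(C)(C)C)C/C(C)=C\CC(=O)OC)C(=O)OC)[C@H](C=C)C(C)(C)[C@H]1O2 | intermediate
28 | B-(C7-alkyl)-9-borabicyclo[3.3.1]nonane | CC[Si](CC)(CC)O[C@H]1[C@@H](O[Si]2(C(C)(C)C)C(C)(C)C)[C@@](C)([C@H]([C@@H](O[Si](C)(C)C(C)(C)C)C/C(C)=C\CC(=O)OC)C(=O)OC)[C@H](CCB3C4CCCC3CCC4)C(C)(C)[C@H]1O2 | intermediate
29 | C7 primary alcohol | CC[Si](CC)(CC)O[C@H]1[C@@H](O[Si]2(C(C)(C)C)C(C)(C)C)[C@@](C)([C@H]([C@@H](O[Si](C)(C)C(C)(C)C)C/C(C)=C\CC(=O)OC)C(=O)OC)[C@H](CCO)C(C)(C)[C@H]1O2 | intermediate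
30 | C7 aldehyde | CC[Si](CC)(CC)O[C@H]1[C@@H](O[Si]2(C(C)(C)C)C(C)(C)C)[C@@](C)([C@H]([C@@H](O[Si](C)(C)C(C)(C)C)C/C(C)=C\CC(=O)OC)C(=O)OC)[C@H](CC=O)C(C)(C)[C@H]1O2 | intermediate
31 | C7 diallyl acetal dimethyl diester | CC[Si](CC)(CC)O[C@H]1[C@@H](O[Si]2(C(C)(C)C)C(C)(C)C)[C@@](C)([C@H]([C@@H](O[Si](C)(C)C(C)(C)C)C/C(C)=C\CC(=O)OC)C(=O)OC)[C@H](CC(OCC=C)OCC=C)C(C)(C)[C@H]1O2 | intermediate
32 | ring A linked to the cycloocta-1,4-diene 8,17-bis(trimethylsilyl) enediol ether, C7 diallyl acetal (key-step precursor) | CC[Si](CC)(CC)O[C@H]1[C@@H](O[Si]2(C(C)(C)C)C(C)(C)C)[C@@](C)([C@H]3/C(O[Si](C)(C)C)=C(O[Si](C)(C)C)\C/C=C(/C)C[C@@H]3O[Si](C)(C)C(C)(C)C)[C@H](CC(OCC=C)OCC=C)C(C)(C)[C@H]1O2 | intermediate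
33 | 6-6-8 tricycle, 7α-allyloxy, 8β-trimethylsilyloxy, C17 ketone (key-step product) | CC[Si](CC)(CC)O[C@H]1[C@@H](O[Si]2(C(C)(C)C)C(C)(C)C)[C@]3(C)[C@H](C[C@H](OCC=C)[C@]4(O[Si](C)(C)C)C(=O)C/C=C(/C)C[C@H](O[Si](C)(C)C(C)(C)C)[C@@H]34)C(C)(C)[C@H]1O2 | intermediate
34 | tricyclic C7 alcohol (2-OTES, 8-OTMS retained) | CC[Si](CC)(CC)O[C@H]1[C@@H](O[Si]2(C(C)(C)C)C(C)(C)C)[C@]3(C)[C@H](C[C@H](O)[C@]4(O[Si](C)(C)C)C(=O)C/C=C(/C)C[C@H](O[Si](C)(C)C(C)(C)C)[C@@H]34)C(C)(C)[C@H]1O2 | intermediate
35 | tricyclic 2,7,8-triol (1,3-silylene, 11-OTBS) | O[C@H]1[C@@H](O[Si]2(C(C)(C)C)C(C)(C)C)[C@]3(C)[C@H](C[C@H](O)[C@]4(O)C(=O)C/C=C(/C)C[C@H](O[Si](C)(C)C(C)(C)C)[C@@H]34)C(C)(C)[C@H]1O2 | intermediate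
36 | tricyclic 2,7-diacetate | CC(=O)O[C@H]1[C@@H](O[Si]2(C(C)(C)C)C(C)(C)C)[C@]3(C)[C@H](C[C@H](OC(C)=O)[C@]4(O)C(=O)C/C=C(/C)C[C@H](O[Si](C)(C)C(C)(C)C)[C@@H]34)C(C)(C)[C@H]1O2 | intermediate
37 | tricyclic 1,3-diol (2,7-diacetate, 11-OTBS) | CC(=O)O[C@H]1[C@@H](O)[C@]2(C)[C@H](C[C@H](OC(C)=O)[C@]3(O)C(=O)C/C=C(/C)C[C@H](O[Si](C)(C)C(C)(C)C)[C@H]32)C(C)(C)[C@H]1O | intermediate
38 | tricyclic 1,3-dibenzoate (11-OTBS) | CC(=O)O[C@H]1[C@@H](OC(=O)c2ccccc2)[C@]2(C)[C@H](C[C@H](OC(C)=O)[C@]3(O)C(=O)C/C=C(/C)C[C@H](O[Si](C)(C)C(C)(C)C)[C@H]32)C(C)(C)[C@H]1OC(=O)c1ccccc1 | intermediate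
39 | C11 alcohol | CC(=O)O[C@H]1[C@@H](OC(=O)c2ccccc2)[C@]2(C)[C@H](C[C@H](OC(C)=O)[C@]3(O)C(=O)C/C=C(/C)C[C@H](O)[C@H]32)C(C)(C)[C@H]1OC(=O)c1ccccc1 | intermediate
40 | CNP0214674.2 | CC(=O)O[C@H]1[C@@H](OC(=O)c2ccccc2)[C@]2(C)[C@H](C[C@H](OC(C)=O)[C@]3(O)C(=O)C/C=C(/C)CC(=O)[C@H]32)C(C)(C)[C@H]1OC(=O)c1ccccc1 | target

Total step count: 24. Longest linear sequence: 22 steps (steps 1–8 and 11–24); steps 9–10 make the chain fragment.

Steps most likely to fail

Step 18. The enol silyl groups may be stripped by adventitious acid before the C7–C8 bond forms, or the facial selectivity at C7 may be poor.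

Step 17. Intermolecular coupling or simple reduction of the hindered C8 ester may outrun the eight-membered ring closure. The fallback closes ring C by a pinacol reaction and sets out from 31. DIBAL-H at −78 °C should reduce both esters to the dialdehyde F1. SmI2 in THF at high dilution couples the two aldehydes to the ring-C 8,17-diol F2. Swern oxidation gives the ring-C 8,17-dione F3, which is used at once. Reductive silylation with zinc and chlorotrimethylsilane gives the bis(silyl) enediol ether 32, where the route is rejoined.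

Step 1. Conversion or enantioselectivity of the catalytic addition to the hindered α-methyl enone may be low. The fallback uses resolution and sets out from 1. The tandem addition/alkylation is run with CuI·SMe2 and no chiral ligand, giving 5 together with its enantiomer F4. TFA in CH2Cl2 removes the tert-butyl group. The racemic acid is resolved by crystallising its salt with the enantiomer of 1-phenylethylamine found in a two-run screen to give the (1S,2R) keto acid F5, with the enantiomeric keto acid F6 staying in the mother liquor. F5 is re-esterified with tert-butyl 2,2,2-trichloroacetimidate and catalytic BF3·OEt2 to give 5, where the route is rejoined.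

Further compounds
F1 | step 17 | C8/C17 dialdehyde with C7 diallyl acetal | CC[Si](CC)(CC)O[C@H]1[C@@H](O[Si]2(C(C)(C)C)C(C)(C)C)[C@@](C)([C@H]([C@@H](O[Si](C)(C)C(C)(C)C)C/C(C)=C\CC=O)C=O)[C@H](CC(OCC=C)OCC=C)C(C)(C)[C@H]1O2
F2 | step 17 | ring-C 8,17-diol | CC[Si](CC)(CC)O[C@H]1[C@@H](O[Si]2(C(C)(C)C)C(C)(C)C)[C@@](C)([C@H]3C(O)C(O)C/C=C(/C)C[C@@H]3O[Si](C)(C)C(C)(C)C)[C@H](CC(OCC=C)OCC=C)C(C)(C)[C@H]1O2
F3 | step 17 | ring-C 8,17-dione | CC[Si](CC)(CC)O[C@H]1[C@@H](O[Si]2(C(C)(C)C)C(C)(C)C)[C@@](C)([C@H]3C(=O)C(=O)C/C=C(/C)C[C@@H]3O[Si](C)(C)C(C)(C)C)[C@H](CC(OCC=C)OCC=C)C(C)(C)[C@H]1O2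
F4 | step 1 | tert-butyl 2-[(1R,2S)-2-ethenyl-1,3,3-trimethyl-6-oxocyclohexyl]acetate (enantiomer of 5) | O=C1[C@](C)(CC(=O)OC(C)(C)C)[C@@H](C=C)C(C)(C)CC1
F5 | step 1 | 2-[(1S,2R)-2-ethenyl-1,3,3-trimethyl-6-oxocyclohexyl]acetic acid | O=C1[C@@](C)(CC(=O)O)[C@H](C=C)C(C)(C)CC1
F6 | step 1 | 2-[(1R,2S)-2-ethenyl-1,3,3-trimethyl-6-oxocyclohexyl]acetic acid | O=C1[C@](C)(CC(=O)O)[C@@H](C=C)C(C)(C)CC1
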